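The plan rests on closing ring A at the angular carbon (drimane numbering). C10 is alpha to C9, the only sp2 carbon of the decalin, so C9 is carried as a ketone inside a monocyclic 2,6-dimethylcyclohex-2-enone whose C5 bears the gem-dimethyl chloropropyl chain. Gamma-deprotonation gives a dienolate whose alpha carbon C10 displaces the primary chloride at C1 under a chiral ammonium counter-ion. This one operation forms the C1–C10 bond, ring A and the quaternary stereocentre and leaves C5=C6, so that hydrogenation anti to the angular methyl then sets the trans ring fusion. The C9 ketone later takes on C11, the arene and chlorine.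

Key step: step 5

Remark: locants C1–C11 in the text are drimane locants (C4 gem-dimethyl carbon, C5 and C10 ring-fusion carbons, C8 the CH–CH3 carbon, C9 the ring carbon of the exocyclic alkene, C11 the chlorinated carbon); in step 5 the catalyst pseudoenantiomer is chosen so that the 8aS ketone is formed.

Step 1
Reactants: 1 (2-methylpropanenitrile); 2 (1-bromo-3-chloropropane)
Product: 3 5-chloro-2,2-dimethylpentanenitrile
Conditions: LiN(i-Pr)2, THF, −78 °C; then 2, −78 to 20 °C
Reagents that add atoms: none
Why: SN2 alkylation of the metalated nitrile, in which the tertiary carbanion displaces bromide in preference to chloride, builds the quaternary C4 with both methyl groups and the C1–C3 chain.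

Step 2
Reactants: 3 (5-chloro-2,2-dimethylpentanenitrile)
Product: 4 6-chloro-3,3-dimethylhexan-2-one
Conditions: MeLi, Et2O, 0 °C; then 2 M HCl, 20 °C
Reagents that add atoms: methyllithium C[Li]; water O
Why: Organolithium addition to a nitrile stops at the N-lithio imine, whose acidic hydrolysis should give the methyl ketone (nitrile-to-ketone synthesis), the primary chloride being inert to MeLi at 0 °C.

Step 3
Reactants: 4 (6-chloro-3,3-dimethylhexan-2-one)
Product: 5 7-chloro-4,4-dimethylhept-1-en-3-one
Conditions: (CH2O)n, N-methylanilinium trifluoroacetate, THF, reflux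
Reagents that add atoms: paraformaldehyde (formaldehyde unit) C=O
Why: The ketone has alpha-hydrogens only on its methyl group, so the Mannich-type alpha-methylenation (Gras conditions) should give the non-enolisable vinyl ketone regiospecifically.

Step 4
Reactants: 5 (7-chloro-4,4-dimethylhept-1-en-3-one); 6 (pentan-3-one)
Product: 8 3-(5-chloro-2-methylpentan-2-yl)-2,6-dimethylcyclohex-2-en-1-one (racemic), via 1,5-diketone 7 (not isolated)
Conditions: 6 (5 equiv), H2SO4 (cat.), toluene, 60 °C then reflux (Dean–Stark)
Reagents that add atoms: none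
Why: Acid-catalysed Robinson annulation, in which the enol of the symmetrical ketone adds to the non-enolisable vinyl ketone and the only six-membered aldol condensation available closes ring B as the tetrasubstituted enone, with no base present that could trigger early alkylation by the chloride.

Step 5
Reactants: 8 (3-(5-chloro-2-methylpentan-2-yl)-2,6-dimethylcyclohex-2-en-1-one)
Product: 9 (8aS)-2,5,5,8a-tetramethyl-3,5,6,7,8,8a-hexahydronaphthalen-1(2H)-one (both C2 epimers)
Conditions: N-(9-anthracenylmethyl)-O-allylcinchonidinium or -cinchoninium bromide (10 mol %; whichever gives (8aS)-9), 50% aq. KOH, toluene, 0 °C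
Reagents that add atoms: none
Why: Proposed new method: hydroxide at the interface removes a gamma-proton (C6–H) of the enone and the extended dienolate O–C9=C10–C5=C6, held as a tight ion pair by the chiral ammonium cation, attacks the primary chloride at C1 through its alpha carbon C10 in an intramolecular SN2 reaction. The closest known reaction types are the deconjugative alpha-alkylation of enone dienolates (KOt-Bu, as in the 4,4-dialkylation of octalones and 3-keto-4-ene steroids) and the cinchona-ammonium phase-transfer alkylation of cyclic ketone enolates to quaternary carbons, which includes ring closures by alkyl chlorides. Ring A closes in the 6-(enolendo)-exo-tet mode, favoured by the gem-dimethyl group in the tether. The new quaternary stereocentre C10 is controlled by the catalyst, which shields one face of the planar dienolate, because the only other stereocentre (C8) epimerises freely and is reset later. The step needs alpha- over gamma- and O-alkylation: C10 carries the largest coefficient of the dienolate HOMO so that kinetic alkylation goes there as in the steroid cases, and O-alkylation would need an eight-membered ring. C5 stays trigonal (C5=C6), so the ring fusion is left open for the hydrogenation that follows.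

Step 6
Reactants: 9 ((8aS)-2,5,5,8a-tetramethyl-3,5,6,7,8,8a-hexahydronaphthalen-1(2H)-one)
Product: 10 (4aS,8aS)-2,5,5,8a-tetramethyloctahydronaphthalen-1(2H)-one (both C2 epimers)
Conditions: H2 (4 atm), 10% Pd/C, EtOAc, 25 °C
Reagents that add atoms: none
Why: Heterogeneous hydrogenation of the trisubstituted C4=C4a alkene should take place on the face opposite to the angular 8a-methyl group (as with 4,4-dimethyl-5-ene steroids), which places the C4a hydrogen trans to that methyl and gives the trans-decalin.

Step 7
Reactants: 10 ((4aS,8aS)-2,5,5,8a-tetramethyloctahydronaphthalen-1(2H)-one)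
Product: 11 (4aS,8aS)-2,5,5,8a-tetramethyl-3,4,4a,5,6,7,8,8a-octahydronaphthalen-1-yl trifluoromethanesulfonate
Conditions: KN(SiMe3)2, THF, −78 °C; PhNTf2, −78 to 0 °C
Reagents that add atoms: N-phenylbis(trifluoromethanesulfonimide) O=S(=O)(N(c1ccccc1)S(=O)(=O)C(F)(F)F)C(F)(F)F
Why: The ketone has a single alpha-hydrogen (C2–H), so enolisation and O-sulfonylation (enol triflate formation) can give only one alkenyl triflate, and both C2 epimers converge on it.

Step 8
Reactants: 12 (2-hydroxy-3-methoxybenzaldehyde)
Product: 13 3-methoxy-2-{[tri(propan-2-yl)silyl]oxy}benzaldehyde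
Conditions: TIPSCl, imidazole, DMF, 25 °C
Reagents that add atoms: chlorotri(propan-2-yl)silane CC(C)[Si](Cl)(C(C)C)C(C)C
Why: Silyl ether protection of the phenol gives a group that should survive the organochromium addition, the dissolving-metal reduction and the amide base, and that leaves with fluoride at the end.

Step 9
Reactants: 11 ((4aS,8aS)-2,5,5,8a-tetramethyl-3,4,4a,5,6,7,8,8a-octahydronaphthalen-1-yl trifluoromethanesulfonate); 13 (3-methoxy-2-{[tri(propan-2-yl)silyl]oxy}benzaldehyde)
Product: 14 (3-methoxy-2-{[tri(propan-2-yl)silyl]oxy}phenyl)[(4aS,8aS)-2,5,5,8a-tetramethyl-3,4,4a,5,6,7,8,8a-octahydronaphthalen-1-yl]methanol (both carbinol epimers)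
Conditions: CrCl2 (4 equiv), NiCl2 (2 mol %), DMF, 25 °C
Reagents that add atoms: none
Why: Nozaki–Hiyama–Kishi coupling, in which the hindered alkenyl triflate is activated by the nickel co-catalyst and handed on to chromium, should form the C9–C11 bond by addition of the alkenylchromium reagent to the aldehyde alone; the carbinol centre is oxidised away in the next step.

Step 10
Reactants: 14 (the allylic benzylic alcohol)
Product: 15 (3-methoxy-2-{[tri(propan-2-yl)silyl]oxy}phenyl)[(4aS,8aS)-2,5,5,8a-tetramethyl-3,4,4a,5,6,7,8,8a-octahydronaphthalen-1-yl]methanone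
Conditions: Dess–Martin periodinane, CH2Cl2, 25 °C
Reagents that add atoms: none
Why: Dess–Martin oxidation of the allylic and benzylic secondary alcohol should give the aryl enone without touching the silyl ether or the alkene.

Step 11
Reactants: 15 (the aryl enone)
Product: 17 (3-methoxy-2-{[tri(propan-2-yl)silyl]oxy}phenyl)[(2S,4aS,8aS)-2,5,5,8a-tetramethyloctahydronaphthalen-1(2H)-ylidene]methyl trifluoromethanesulfonate (E/Z mixture), via lithium enolate 16 (not isolated)
Conditions: Li (2.2 equiv), t-BuOH (1.0 equiv), NH3(l)/THF, −78 °C; NH3 evaporated; PhNTf2, THF, 0 to 25 °C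
Reagents that add atoms: N-phenylbis(trifluoromethanesulfonimide) O=S(=O)(N(c1ccccc1)S(=O)(=O)C(F)(F)F)C(F)(F)F
Why: Dissolving-metal reduction of the enone with trapping of the regiodefined enolate on oxygen (reductive enolate triflation) should protonate C8 on the face opposite to the axial angular methyl group, a course that also frees the C8 methyl from allylic 1,3-strain with the exocyclic enolate, which sets the 2S centre.

Step 12
Reactants: 17 (the enol triflate as E/Z mixture)
Product: 18 {2-[(E)-chloro[(2S,4aS,8aS)-2,5,5,8a-tetramethyloctahydronaphthalen-1(2H)-ylidene]methyl]-6-methoxyphenoxy}tri(propan-2-yl)silane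
Conditions: n-Bu4NCl (5 equiv), 2,6-di-tert-butylpyridine (0.2 equiv), (CF3)2CHOH, 40 °C
Reagents that add atoms: tetrabutylammonium chloride CCCC[N+](CCCC)(CCCC)CCCC.[Cl-]
Why: Solvolytic vinylic substitution (SN1 through a linear alpha-aryl vinyl cation, a classical reaction of alpha-arylvinyl triflates in ionising solvents) lets both triflate isomers converge on one cation, which chloride should attack in the alkene plane from the side of C8 (only an equatorial hydrogen in that plane) and not from the side of the quaternary C10 (ring CH2 in that plane), giving the E chloroalkene.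

Step 13
Reactants: 18 (the silyl-protected E chloroalkene)
Product: 20 2-[(E)-chloro[(2S,4aS,8aS)-2,5,5,8a-tetramethyloctahydronaphthalen-1(2H)-ylidene]methyl]-6-methoxycyclohexa-2,5-diene-1,4-dione (CNP0249629.1), via phenol 19 (not isolated)
Conditions: TBAF, THF, 0 °C; then K2[ON(SO3)2], KH2PO4, H2O/acetone, 0 to 25 °C
Reagents that add atoms: potassium nitrosodisulfonate [K+].[K+].[O-]S(=O)(=O)N([O])S(=O)(=O)[O-]
Why: Fluoride cleaves the aryl silyl ether and the freed 2,6-disubstituted phenol, whose para position is open, should be oxidised to the para-quinone (Teuber oxidation) under conditions that leave the chloroalkene and the three stereocentres untouched.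

Compound list
1 | 2-methylpropanenitrile | CC(C)C#N | starting material
2 | 1-bromo-3-chloropropane | ClCCCBr | starting material
3 | 5-chloro-2,2-dimethylpentanenitrile | CC(C)(CCCCl)C#N | intermediate
4 | 6-chloro-3,3-dimethylhexan-2-one | CC(=O)C(C)(C)CCCCl | intermediate
5 | 7-chloro-4,4-dimethylhept-1-en-3-one | C=CC(=O)C(C)(C)CCCCl | intermediate
6 | pentan-3-one | CCC(=O)CC | starting material
7 | 11-chloro-4,8,8-trimethylundecane-3,7-dione (racemic, not isolated) | CCC(=O)C(C)CCC(=O)C(C)(C)CCCCl | intermediate
8 | 3-(5-chloro-2-methylpentan-2-yl)-2,6-dimethylcyclohex-2-en-1-one (racemic) | O=C1C(C)CCC(C(C)(C)CCCCl)=C1C | intermediate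
9 | (8aS)-2,5,5,8a-tetramethyl-3,5,6,7,8,8a-hexahydronaphthalen-1(2H)-one (both C2 epimers) | O=C1C(C)CC=C2C(C)(C)CCC[C@]12C | intermediate
10 | (4aS,8aS)-2,5,5,8a-tetramethyloctahydronaphthalen-1(2H)-one (both C2 epimers) | O=C1C(C)CC[C@H]2C(C)(C)CCC[C@]12C | intermediate
11 | (4aS,8aS)-2,5,5,8a-tetramethyl-3,4,4a,5,6,7,8,8a-octahydronaphthalen-1-yl trifluoromethanesulfonate | FC(F)(F)S(=O)(=O)OC1=C(C)CC[C@H]2C(C)(C)CCC[C@]12C | intermediate
12 | 2-hydroxy-3-methoxybenzaldehyde | O=Cc1cccc(OC)c1O | starting material
13 | 3-methoxy-2-{[tri(propan-2-yl)silyl]oxy}benzaldehyde | O=Cc1cccc(OC)c1O[Si](C(C)C)(C(C)C)C(C)C | intermediate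
14 | (3-methoxy-2-{[tri(propan-2-yl)silyl]oxy}phenyl)[(4aS,8aS)-2,5,5,8a-tetramethyl-3,4,4a,5,6,7,8,8a-octahydronaphthalen-1-yl]methanol (both carbinol epimers) | COc1cccc(C(O)C2=C(C)CC[C@H]3C(C)(C)CCC[C@]23C)c1O[Si](C(C)C)(C(C)C)C(C)C | intermediate
15 | (3-methoxy-2-{[tri(propan-2-yl)silyl]oxy}phenyl)[(4aS,8aS)-2,5,5,8a-tetramethyl-3,4,4a,5,6,7,8,8a-octahydronaphthalen-1-yl]methanone | COc1cccc(C(=O)C2=C(C)CC[C@H]3C(C)(C)CCC[C@]23C)c1O[Si](C(C)C)(C(C)C)C(C)C | intermediate
16 | lithium (3-methoxy-2-{[tri(propan-2-yl)silyl]oxy}phenyl)[(2S,4aS,8aS)-2,5,5,8a-tetramethyloctahydronaphthalen-1(2H)-ylidene]methanolate (E/Z mixture, not isolated) | COc1cccc(C(O[Li])=C2[C@@H](C)CC[C@H]3C(C)(C)CCC[C@]23C)c1O[Si](C(C)C)(C(C)C)C(C)C | intermediate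
17 | (3-methoxy-2-{[tri(propan-2-yl)silyl]oxy}phenyl)[(2S,4aS,8aS)-2,5,5,8a-tetramethyloctahydronaphthalen-1(2H)-ylidene]methyl trifluoromethanesulfonate (E/Z mixture) | COc1cccc(C(OS(=O)(=O)C(F)(F)F)=C2[C@@H](C)CC[C@H]3C(C)(C)CCC[C@]23C)c1O[Si](C(C)C)(C(C)C)C(C)C | intermediate
18 | {2-[(E)-chloro[(2S,4aS,8aS)-2,5,5,8a-tetramethyloctahydronaphthalen-1(2H)-ylidene]methyl]-6-methoxyphenoxy}tri(propan-2-yl)silane | COc1cccc(/C(Cl)=C2/[C@@H](C)CC[C@H]3C(C)(C)CCC[C@]23C)c1O[Si](C(C)C)(C(C)C)C(C)C | intermediate
19 | 2-[(E)-chloro[(2S,4aS,8aS)-2,5,5,8a-tetramethyloctahydronaphthalen-1(2H)-ylidene]methyl]-6-methoxyphenol (not isolated) | COc1cccc(/C(Cl)=C2/[C@@H](C)CC[C@H]3C(C)(C)CCC[C@]23C)c1O | intermediate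
20 | 2-[(E)-chloro[(2S,4aS,8aS)-2,5,5,8a-tetramethyloctahydronaphthalen-1(2H)-ylidene]methyl]-6-methoxycyclohexa-2,5-diene-1,4-dione (CNP0249629.1) | COC1=CC(=O)C=C(/C(Cl)=C2/[C@@H](C)CC[C@H]3C(C)(C)CCC[C@]23C)C1=O | target

Total step count: 13. Longest linear sequence: 12 steps (steps 1 to 7 and 9 to 13); step 8 is a one-step side branch.

Steps most likely to fail

Step 5 (proposed new method). What may go wrong is poor facial discrimination of the dienolate inside the ammonium ion pair, a racemic background alkylation at the interface, or a sluggish displacement of the chloride at 0 °C. The fallback sets out from 8 and gives up catalytic induction for resolution. KOt-Bu in t-BuOH/THF at 25 °C (the known deconjugative alpha-alkylation of enone dienolates) should close the same ring without stereocontrol and give racemic 2,5,5,8a-tetramethyl-3,5,6,7,8,8a-hexahydronaphthalen-1(2H)-one F1. After equilibration of C2 by the base, the enantiomers are separated by preparative chromatography on a chiral stationary phase, and the pooled 8aS fractions are 9, where the route is rejoined.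

Step 12. What may go wrong is incomplete ionisation of the hindered enol triflate, capture of the vinyl cation by the solvent, or unselective approach of chloride to the two sides of the cation. The fallback sets out from 17 and replaces the cationic substitution by a metal-catalysed exchange. Ni(cod)2 (10 mol %) and LiCl in DMA/THF at 25 °C (nickel-catalysed halogenation of enol triflates through oxidative addition and C–Cl reductive elimination) should give 18 together with {2-[(Z)-chloro[(2S,4aS,8aS)-2,5,5,8a-tetramethyloctahydronaphthalen-1(2H)-ylidene]methyl]-6-methoxyphenoxy}tri(propan-2-yl)silane F2, in a ratio that follows the triflate geometry. F2 is separated and brought back into equilibrium with 18 by thioxanthone-sensitised irradiation (energy-transfer E/Z isomerisation of the aryl alkene); the E isomer collected over the cycles is 18.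

Step 11. What may go wrong is protonation of C8 from the wrong face during the dissolving-metal reduction, over-reduction of the aryl ketone, or slow O-sulfonylation of the very hindered enolate. The fallback sets out from 15 and separates reduction from enolisation. Hydrogenation (H2, 50 atm, Pd/C, EtOAc) should add both hydrogens on the face opposite to the angular methyl group and give (3-methoxy-2-{[tri(propan-2-yl)silyl]oxy}phenyl)[(1S,2S,4aS,8aS)-2,5,5,8a-tetramethyldecahydronaphthalen-1-yl]methanone F3. Its only enolisable position is C1–H, so KN(SiMe3)2 and PhNTf2 in THF (−78 to 0 °C) should then give 17.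

Further compounds
F1 | step 5 | racemic 2,5,5,8a-tetramethyl-3,5,6,7,8,8a-hexahydronaphthalen-1(2H)-one | O=C1C(C)CC=C2C(C)(C)CCCC12C
F2 | step 12 | {2-[(Z)-chloro[(2S,4aS,8aS)-2,5,5,8a-tetramethyloctahydronaphthalen-1(2H)-ylidene]methyl]-6-methoxyphenoxy}tri(propan-2-yl)silane | COc1cccc(/C(Cl)=C2\[C@@H](C)CC[C@H]3C(C)(C)CCC[C@]23C)c1O[Si](C(C)C)(C(C)C)C(C)C
F3 | step 11 | (3-methoxy-2-{[tri(propan-2-yl)silyl]oxy}phenyl)[(1S,2S,4aS,8aS)-2,5,5,8a-tetramethyldecahydronaphthalen-1-yl]methanone | COc1cccc(C(=O)[C@H]2[C@@H](C)CC[C@H]3C(C)(C)CCC[C@]23C)c1O[Si](C(C)C)(C(C)C)C(C)C
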